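**Assumption:** the target is achiral (no stereocentre, freely rotating 2-aryl bond), so no stereocontrol is needed. Phloroacetophenone, 1,2,3,4-tetramethoxybenzene and TMPZnCl·LiCl (THF solution) are taken as catalogue items.

## Retrosynthetic overview

1. The target comes from its 5,7-di-O-benzyl ether by hydrogenolysis; the four methyl ethers of ring B are carried through untouched.
2. Key C–C bond C2–C1′: chromone C2 is the acceptor (β) carbon of the vinylogous ester in classical flavone syntheses. Here it is the donor: a 2-zincated chromone (β-acylvinyl anion, a homoenolate-type d3 synthon) is joined to the electrophilic ipso carbon of 1-iodo-2,3,4,5-tetramethoxybenzene.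
3. The 5,7-bis(benzyloxy)chromone comes from di-O-benzyl phloroacetophenone and DMF dimethyl acetal (which supplies C2), and that from phloroacetophenone.
4. The aryl iodide comes from 1,2,3,4-tetramethoxybenzene by electrophilic iodination.
5. Ring order: rings A and B are bought intact; the pyranone ring C is closed first on ring A, and ring B is attached last.

## Route

Step 1
Reactants: 1 2',4',6'-trihydroxyacetophenone; 2 benzyl bromide
Product: 3 1-[2,4-bis(benzyloxy)-6-hydroxyphenyl]ethan-1-one
Conditions: BnBr (2.1 equiv), K2CO3 (2.2 equiv), DMF, 0 °C → rt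
Reagents that add atoms: benzyl bromide (2), BrCc1ccccc1
Why: Williamson etherification caps the 4-OH and one 2-OH, while the remaining ortho-OH, hydrogen-bonded to the acetyl C=O, is the least acidic and least nucleophilic and stays free.

Step 2
Reactants: 3 1-[2,4-bis(benzyloxy)-6-hydroxyphenyl]ethan-1-one; 4 N,N-dimethylformamide dimethyl acetal
Product: 6 5,7-bis(benzyloxy)-4H-chromen-4-one, via enaminone 5 (not isolated)
Conditions: DMF-DMA (3 equiv), toluene, 95 °C; evaporate; then 2 M HCl, CH2Cl2, rt
Reagents that add atoms: N,N-dimethylformamide dimethyl acetal (4), COC(OC)N(C)C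
Why: Enaminone condensation of the methyl ketone with the amide acetal, then acid-promoted intramolecular oxa-Michael addition of the free phenol and loss of dimethylamine, closes the pyranone ring (enaminone route to chromones); benzyl ethers survive both stages.

Step 3
Reactants: 7 1,2,3,4-tetramethoxybenzene; 8 N-iodosuccinimide
Product: 9 1-iodo-2,3,4,5-tetramethoxybenzene
Conditions: NIS (1.05 equiv), TFA (0.3 equiv), MeCN, rt, dark
Reagents that add atoms: N-iodosuccinimide (8), O=C1CCC(=O)N1I
Why: Electrophilic aromatic iodination (SEAr) at one of the two equivalent, strongly activated free positions; the first iodine slows a second substitution, so one equivalent gives the mono-iodide.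

Step 4
Reactants: 6 5,7-bis(benzyloxy)-4H-chromen-4-one; 10 TMPZnCl·LiCl; 9 1-iodo-2,3,4,5-tetramethoxybenzene
Product: 12 5,7-bis(benzyloxy)-2',3',4',5'-tetramethoxyflavone, via chromon-2-ylzinc chloride 11 (not isolated)
Conditions: 6 (1.2 equiv), TMPZnCl·LiCl (1.4 equiv), THF, 25 °C, no Mg salts or BF3; then 9 (1.0 equiv), Pd(OAc)2 (2 mol%), SPhos (4 mol%), 50 °C
Reagents that add atoms: 1-iodo-2,3,4,5-tetramethoxybenzene (9), COc1cc(I)c(OC)c(OC)c1OC; TMPZnCl·LiCl (10), CC1(C)CCCC(C)(C)N1[Zn]Cl.[Li+].[Cl-] (zinc and chlorine of 11 only)
Why: Directed C–H zincation with the hindered TMP–zinc amide, in the absence of a carbonyl-bound Lewis acid, removes the most acidic vinylic proton (C2–H, next to the ring oxygen), so the normally electrophilic β-carbon of the vinylogous ester becomes a carbon nucleophile (β-acylvinyl anion, homoenolate-type d3 synthon) that is joined to the electrophilic ipso carbon of 9 by Negishi cross-coupling; no stereocentre is formed.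

Step 5
Reactants: 12 5,7-bis(benzyloxy)-2',3',4',5'-tetramethoxyflavone
Product: 13 5,7-dihydroxy-2',3',4',5'-tetramethoxyflavone
Conditions: H2 (1 atm), 10% Pd/C, THF–MeOH, rt, stop at full conversion
Reagents that add atoms: none
Why: Catalytic hydrogenolysis cleaves the two benzyl aryl ethers, while the aryl methyl ethers are inert and the conjugated C2=C3 bond of the flavone is not reduced at 1 atm and room temperature.

## Compound list

1 | 2',4',6'-trihydroxyacetophenone (phloroacetophenone) | CC(=O)c1c(O)cc(O)cc1O | starting material
2 | benzyl bromide | BrCc1ccccc1 | starting material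
3 | 1-[2,4-bis(benzyloxy)-6-hydroxyphenyl]ethan-1-one | CC(=O)c1c(O)cc(OCc2ccccc2)cc1OCc1ccccc1 | intermediate
4 | N,N-dimethylformamide dimethyl acetal | COC(OC)N(C)C | starting material
5 | (E)-1-[2,4-bis(benzyloxy)-6-hydroxyphenyl]-3-(dimethylamino)prop-2-en-1-one | CN(C)/C=C/C(=O)c1c(O)cc(OCc2ccccc2)cc1OCc1ccccc1 | intermediate
6 | 5,7-bis(benzyloxy)-4H-chromen-4-one | O=c1ccoc2cc(OCc3ccccc3)cc(OCc3ccccc3)c12 | intermediate
7 | 1,2,3,4-tetramethoxybenzene | COc1ccc(OC)c(OC)c1OC | starting material
8 | N-iodosuccinimide | O=C1CCC(=O)N1I | starting material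
9 | 1-iodo-2,3,4,5-tetramethoxybenzene | COc1cc(I)c(OC)c(OC)c1OC | intermediate
10 | (2,2,6,6-tetramethylpiperidin-1-yl)zinc chloride lithium chloride complex (TMPZnCl·LiCl) | CC1(C)CCCC(C)(C)N1[Zn]Cl.[Li+].[Cl-] | starting material
11 | [5,7-bis(benzyloxy)-4-oxo-4H-chromen-2-yl]zinc chloride | O=c1cc([Zn]Cl)oc2cc(OCc3ccccc3)cc(OCc3ccccc3)c12 | intermediate
12 | 5,7-bis(benzyloxy)-2',3',4',5'-tetramethoxyflavone | COc1cc(-c2cc(=O)c3c(OCc4ccccc4)cc(OCc4ccccc4)cc3o2)c(OC)c(OC)c1OC | intermediate
13 | 5,7-dihydroxy-2',3',4',5'-tetramethoxyflavone | COc1cc(-c2cc(=O)c3c(O)cc(O)cc3o2)c(OC)c(OC)c1OC | target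

## Step count and risks

Total step count: 5.
Longest linear sequence: 4 (steps 1, 2, 4, 5; step 3 is the convergent branch).

**Step 4 (most likely to fail).** The electron-rich 5,7-dialkoxy chromone may zincate slowly or partly at C3, and the hindered, electron-rich iodide may couple sluggishly. The fallback sets out from 3 and comes back at 12. Claisen condensation of 3 with diethyl oxalate (NaOEt, EtOH), then cyclodehydration with HCl in EtOH, gives ethyl 5,7-bis(benzyloxy)-4-oxo-4H-chromene-2-carboxylate F1. Mild saponification (aq. Na2CO3, EtOH, then acidify) gives 5,7-bis(benzyloxy)-4-oxo-4H-chromene-2-carboxylic acid F2. Palladium-catalysed, silver-mediated decarboxylative arylation of F2 with 9 (PdCl2, PPh3, Ag2CO3, DMSO–DMF, about 130 °C) then gives 12. The carboxylate fixes the site: loss of CO2 generates the C2 donor (chromon-2-yl–silver) regiospecifically, so C2 is still the nucleophilic partner. This decarboxylative coupling is argued by analogy with furan- and benzofuran-2-carboxylic acids and is less certain than the main step.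

**Step 1.** The phloroglucinol nucleus can give mono-, tri- and C-benzylated by-products, so the yield of 3 may be modest. The fallback sets out from 1 and comes back at 6 by building the pyranone before protecting. Compound 1 is treated with triethyl orthoformate and 70% HClO4, and the resulting 4-ethoxybenzopyrylium salt is hydrolysed in hot water to 5,7-dihydroxy-4H-chromen-4-one F3. Exhaustive benzylation (BnBr 2.5 equiv, K2CO3, DMF, 70 °C) then gives 6 with no selectivity demand, because both hydroxyls must be capped.

**Step 5.** The C2=C3 bond may be over-reduced to the flavanone, or the 7-O-benzyl group may cleave incompletely. The fallback sets out from 12 and comes back at 13 by non-reductive Lewis-acid debenzylation: BCl3 (4 equiv) and pentamethylbenzene (6 equiv) in CH2Cl2 at −78 °C, with the benzyl cations trapped by the arene and the methyl ethers left intact at this temperature. It makes no new compound (F0).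

## Further compounds

F1 | step 4 | ethyl 5,7-bis(benzyloxy)-4-oxo-4H-chromene-2-carboxylate | CCOC(=O)c1cc(=O)c2c(OCc3ccccc3)cc(OCc3ccccc3)cc2o1
F2 | step 4 | 5,7-bis(benzyloxy)-4-oxo-4H-chromene-2-carboxylic acid | OC(=O)c1cc(=O)c2c(OCc3ccccc3)cc(OCc3ccccc3)cc2o1
F3 | step 1 | 5,7-dihydroxy-4H-chromen-4-one | O=c1ccoc2cc(O)cc(O)c12
F0 | step 5 | none | none
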